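## Retrosynthetic overview

1. The target is opened at C8–C15′ and C13–C14′: a perezone-type cationic [5+2] cycloaddition between the hydroxy-p-quinone taiwaniaquinone A (C8–C9–C11–C12–C13 unit) and the terminal vinyl group of (12E)-labda-8(17),12,14-trien-18-oic acid.
2. Taiwaniaquinone A comes from (+)-carnosic acid: C20 CO2H → CH3, Δ6 by DDQ, ring B contracted 6 → 5 by an iodine(III) 1,2-aryl shift, C14 oxygen by Br → OMe, then demethylation and oxidation.
3. The trienoic acid comes from (−)-levopimaric acid: ozonolysis removes C13–C17 of ring C (leaving C8 ketone and C12 aldehyde), then an E-selective Wittig reaction and a double methylenation.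
4. Ring order: rings A/B of both halves and the six-membered ring C are bought; the cyclopentane ring B of the quinone half forms in step 6; the bicyclo[3.2.1]octenedione core (with C8, C13, C14′) forms last, in step 13.

Assumption: (+)-carnosic acid (rosemary) and (−)-levopimaric acid (pine oleoresin resin acid) are taken as purchasable, inexpensive natural products; abietane/labdane numbering is used, labdane locants are primed in the target, and in the ring-contracted series C6 is the ring carbon and C7 the exocyclic one-carbon unit.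

## Route

Step 1
Reactants: 1 (+)-carnosic acid
Product: 2 methyl (5S,10R)-11,12-dimethoxyabieta-8,11,13-trien-20-oate
Conditions: MeI, K2CO3, DMF, Ar, rt → 50 °C
Reagents that add atoms: iodomethane, CI
Why: Exhaustive SN2 O-methylation (Williamson etherification plus carboxylate alkylation) masks the air-sensitive catechol and the acid without touching C5 or C10.

Step 2
Reactants: 2 methyl 11,12-dimethoxyabieta-8,11,13-trien-20-oate
Product: 3 alcohol (5S,10R)-11,12-dimethoxyabieta-8,11,13-trien-20-ol
Conditions: LiAlH4, THF, reflux; aq. NaOH work-up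
Reagents that add atoms: none
Why: Hydride reduction of the hindered neopentyl ester to the primary alcohol breaks no bond at C10, so its configuration is kept.

Step 3
Reactants: 3 alcohol 11,12-dimethoxyabieta-8,11,13-trien-20-ol
Product: 4 aldehyde (5S,10R)-11,12-dimethoxyabieta-8,11,13-trien-20-al
Conditions: Dess–Martin periodinane, CH2Cl2, rt
Reagents that add atoms: none
Why: Dess–Martin oxidation stops at the non-enolisable aldehyde and avoids the C20 cation (ring expansion to an icetexane) that sulfonate activation of 3 would cause.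

Step 4
Reactants: 4 aldehyde 11,12-dimethoxyabieta-8,11,13-trien-20-al
Product: 6 dimethyl ether (5S,10S)-11,12-dimethoxyabieta-8,11,13-triene, via C20 aldehyde hydrazone 5 (not isolated)
Conditions: N2H4·H2O, KOH, diethylene glycol, 130 °C, then 210 °C
Reagents that add atoms: none
Why: Wolff–Kishner (Huang-Minlon) reduction turns the quaternary, non-epimerisable aldehyde into the C20 methyl group through the hydrazone and loss of N2.

Step 5
Reactants: 6 dimethyl ether 11,12-dimethoxyabieta-8,11,13-triene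
Product: 7 styrene (5S,10S)-11,12-dimethoxyabieta-6,8,11,13-tetraene
Conditions: DDQ (1.2 equiv), 1,4-dioxane, rt → 60 °C
Reagents that add atoms: none
Why: DDQ dehydrogenation removes hydride from benzylic C7 (cation para to the 12-OMe) and then H6, giving the conjugated Δ6 alkene with C5 and C10 untouched.

Step 6
Reactants: 7 styrene 11,12-dimethoxyabieta-6,8,11,13-tetraene
Product: 8 ring-contracted acetal (5S,6R,10S)-7,7,11,12-tetramethoxy-8(7→6)abeo-abieta-8,11,13-triene (ring B = C5–C6–C8–C9–C10; 6α-CH(OMe)2 cis to 5α-H and trans to 10β-CH3)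
Conditions: PhI(OH)OTs (1.2 equiv), MeOH, 0 °C → rt
Reagents that add atoms: methanol, CO
Why: Iodine(III)-mediated oxidative ring contraction (Koser reagent, semipinacol-type 1,2-aryl shift): the iodane adds to C6 from the α-face (the β-face is screened by the axial C19 and C20 methyls), methanol adds at benzylic C7, and aryl carbon C8 migrates to C6 with inversion as PhI leaves, placing CH(OMe)2 on the α-face (6R), which is also the thermodynamically preferred arrangement.

Step 7
Reactants: 8 ring-contracted acetal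
Product: 9 aryl bromide (5S,6R,10S)-14-bromo-7,7,11,12-tetramethoxy-8(7→6)abeo-abieta-8,11,13-triene
Conditions: NBS (1.05 equiv), MeCN, 0 °C, dark
Reagents that add atoms: N-bromosuccinimide, BrN1C(=O)CCC1=O
Why: Electrophilic aromatic bromination occurs at the only free ring position, C14 (para to the 11-OMe), under ionic conditions that leave the acetal and the benzylic C–H bonds alone.

Step 8
Reactants: 9 aryl bromide
Product: 10 trimethoxyarene (5S,6R,10S)-7,7,11,12,14-pentamethoxy-8(7→6)abeo-abieta-8,11,13-triene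
Conditions: NaOMe, CuI (cat.), DMF–MeOH, 110 °C
Reagents that add atoms: sodium methoxide, [Na+].[O-]C
Why: Copper-catalysed Ullmann-type methoxylation replaces Br by OMe and completes the 11,12,14-oxygenation pattern; the basic medium does not affect the acetal or any stereocentre.

Step 9
Reactants: 10 trimethoxyarene
Product: 12 taiwaniaquinone A [(5S,6R,10S)-12-hydroxy-11,14-dioxo-8(7→6)abeo-abieta-8,12-dien-7-al], via hydroxyhydroquinone aldehyde 11 (not isolated)
Conditions: BBr3 (8 equiv), CH2Cl2, −78 → 0 °C; H2O; then aq. FeCl3, EtOAc, rt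
Reagents that add atoms: water, O
Why: BBr3 cleaves the three aryl methyl ethers and opens the acetal, water releases the aldehyde and the 11,12,14-triol, and Fe(III) oxidises the triol to the 12-hydroxy-11,14-quinone, while the acidic medium keeps or equilibrates C6 to the stable 6α-CHO epimer.

Step 10
Reactants: 13 (−)-levopimaric acid
Product: 14 keto aldehyde acid 8,12-dioxo-13,14,15,16,17-pentanorlabdan-18-oic acid (4α-CO2H, 5α-H, 9α-H, 10β-CH3)
Conditions: O3, pyridine (4 equiv), CH2Cl2, −78 °C; N2 purge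
Reagents that add atoms: ozone, [O-][O+]=O
Why: Pyridine-mediated reductive ozonolysis cleaves both double bonds of the ring-C diene (C8=C14 and C12=C13) and excises C13–C17, leaving the C8 ketone and C12 aldehyde; C9 keeps its equatorial β side chain, which is also the thermodynamic epimer.

Step 11
Reactants: 14 keto aldehyde acid
Product: 15 enal acid (12E)-8,14-dioxo-15,17-dinorlabd-12-en-18-oic acid
Conditions: Ph3P=C(CH3)CHO (2.5 equiv), toluene, 80 °C; dilute acid work-up
Reagents that add atoms: 2-(triphenylphosphoranylidene)propanal, CC(C=O)=P(c1ccccc1)(c1ccccc1)c1ccccc1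
Why: Wittig olefination with the stabilised ylide is aldehyde-selective (the C8 ketone is inert) and E-selective, and the excess ylide tolerates the free carboxylic acid.

Step 12
Reactants: 15 enal acid
Product: 16 trienoic acid (4R,5R,9S,10R,12E)-labda-8(17),12,14-trien-18-oic acid
Conditions: Ph3PCH3Br (5 equiv), KOtBu (4.8 equiv), THF, 0 → 50 °C; aq. NH4Cl/citric acid
Reagents that add atoms: methyltriphenylphosphonium bromide, C[P+](c1ccccc1)(c1ccccc1)c1ccccc1.[Br-]
Why: Double Wittig methylenation with the non-stabilised ylide converts the enal into the 1,3-diene and the C8 ketone into the exocyclic methylene (the first equivalent only forms the carboxylate), with C9 already in its favoured configuration.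

Step 13
Reactants: 12 taiwaniaquinone A; 16 trienoic acid (12E)-labda-8(17),12,14-trien-18-oic acid
Product: 17 target CNP0256710.1 [quinone half 5S,6R,8S,10S,13R; labdane half 4′R,5′R,9′S,10′R,14′S,12′E; C15′ bonded to C8 and C14′ to C13, giving an 11-hydroxy-12,14-dioxo bicyclo[3.2.1]oct-9(11)-ene core]
Conditions: 16 (1.5 equiv), BF3·OEt2 (1.5 equiv, promoter, not consumed), CH2Cl2, −78 → −30 °C; pH 7 buffer
Reagents that add atoms: none
Why: Perezone–pipitzol-type cationic [5+2] cycloaddition: BF3 activation at the C11 carbonyl makes the hydroxyquinone a 2-hydroxypentadienyl cation, the terminal CH2 (C15′) bonds to electrophilic C8 and the allyl cation is closed at C14′ by enol carbon C13 on the α-face (anti to the axial 10β-methyl) with the residual alkene endo under the C9=C11–C12 bridge, which sets C8 (S), C13 (R) and C14′ (S), and because C8 becomes quaternary no re-aromatising pathway competes.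

## Compound list

1 | (+)-carnosic acid, (5S,10R)-11,12-dihydroxyabieta-8,11,13-trien-20-oic acid | CC(C)c1cc2c(c(O)c1O)[C@@]1(C(=O)O)CCCC(C)(C)[C@@H]1CC2 | starting material
2 | methyl (5S,10R)-11,12-dimethoxyabieta-8,11,13-trien-20-oate | COc1c(OC)c(C(C)C)cc2c1[C@@]1(C(=O)OC)CCCC(C)(C)[C@@H]1CC2 | intermediate
3 | (5S,10R)-11,12-dimethoxyabieta-8,11,13-trien-20-ol | COc1c(OC)c(C(C)C)cc2c1[C@@]1(CO)CCCC(C)(C)[C@@H]1CC2 | intermediate
4 | (5S,10R)-11,12-dimethoxyabieta-8,11,13-trien-20-al | COc1c(OC)c(C(C)C)cc2c1[C@@]1(C=O)CCCC(C)(C)[C@@H]1CC2 | intermediate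
5 | C20 hydrazone of 4 | COc1c(OC)c(C(C)C)cc2c1[C@@]1(C=NN)CCCC(C)(C)[C@@H]1CC2 | intermediate
6 | (5S,10S)-11,12-dimethoxyabieta-8,11,13-triene | COc1c(OC)c(C(C)C)cc2c1[C@@]1(C)CCCC(C)(C)[C@@H]1CC2 | intermediate
7 | (5S,10S)-11,12-dimethoxyabieta-6,8,11,13-tetraene | COc1c(OC)c(C(C)C)cc2c1[C@@]1(C)CCCC(C)(C)[C@@H]1C=C2 | intermediate
8 | (5S,6R,10S)-7,7,11,12-tetramethoxy-8(7→6)abeo-abieta-8,11,13-triene (6α-dimethoxymethyl, five-membered ring B) | COc1c(OC)c(C(C)C)cc2c1[C@@]1(C)CCCC(C)(C)[C@@H]1[C@H]2C(OC)OC | intermediate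
9 | (5S,6R,10S)-14-bromo-7,7,11,12-tetramethoxy-8(7→6)abeo-abieta-8,11,13-triene | COc1c(OC)c(C(C)C)c(Br)c2c1[C@@]1(C)CCCC(C)(C)[C@@H]1[C@H]2C(OC)OC | intermediate
10 | (5S,6R,10S)-7,7,11,12,14-pentamethoxy-8(7→6)abeo-abieta-8,11,13-triene | COc1c(OC)c(C(C)C)c(OC)c2c1[C@@]1(C)CCCC(C)(C)[C@@H]1[C@H]2C(OC)OC | intermediate
11 | (5S,6R,10S)-11,12,14-trihydroxy-8(7→6)abeo-abieta-8,11,13-trien-7-al | Oc1c(O)c(C(C)C)c(O)c2c1[C@@]1(C)CCCC(C)(C)[C@@H]1[C@H]2C=O | intermediate
12 | taiwaniaquinone A, (5S,6R,10S)-12-hydroxy-11,14-dioxo-8(7→6)abeo-abieta-8,12-dien-7-al | OC1=C(C(C)C)C(=O)C2=C(C1=O)[C@@]1(C)CCCC(C)(C)[C@@H]1[C@H]2C=O | intermediate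
13 | (−)-levopimaric acid, (4R,5R,9S,10R)-abieta-8(14),12-dien-18-oic acid | CC(C)C1=CC[C@H]2C(=C1)CC[C@@H]1[C@]2(C)CCC[C@@]1(C)C(=O)O | starting material
14 | 8,12-dioxo-13,14,15,16,17-pentanorlabdan-18-oic acid (4α-CO2H, 5α-H, 9α-H, 10β-CH3) | O=CC[C@H]2C(=O)CC[C@@H]1[C@]2(C)CCC[C@@]1(C)C(=O)O | intermediate
15 | (12E)-8,14-dioxo-15,17-dinorlabd-12-en-18-oic acid | O=C/C(C)=C/C[C@H]2C(=O)CC[C@@H]1[C@]2(C)CCC[C@@]1(C)C(=O)O | intermediate
16 | (4R,5R,9S,10R,12E)-labda-8(17),12,14-trien-18-oic acid | C=C/C(C)=C/C[C@H]2C(=C)CC[C@@H]1[C@]2(C)CCC[C@@]1(C)C(=O)O | intermediate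
17 | CNP0256710.1, [5+2] adduct of 12 and 16 | C=C1CC[C@@H]2[C@](C)(CCC[C@@]2(C)C(=O)O)[C@H]1C/C=C(\C)[C@@H]1C[C@@]23C(=O)[C@]1(C(C)C)C(=O)C(O)=C2[C@@]1(C)CCCC(C)(C)[C@@H]1[C@H]3C=O | target

## Step count and risks

Total: 13 steps. Longest linear sequence: 10 steps (steps 1–9, then step 13); the labdane branch is steps 10–12.

**Step 13 ([5+2] cycloaddition).** This is the least certain step: it is intermolecular, both new bonds form at fully substituted carbons, the exocyclic alkene and the aldehyde are acid-sensitive, and facial/endo selectivity rests on substrate control only. The fallback sets out from 12 and 16 and comes back at 17. Acid 16 is esterified (allyl bromide, K2CO3, DMF) to allyl (12E)-labda-8(17),12,14-trien-18-oate F1. Quinone 12 is O-benzylated (BnBr, Ag2O) to 12-O-benzyltaiwaniaquinone A F2. TiCl4 in CH2Cl2 at −78 °C then promotes an alkoxyquinone [5+2] cycloaddition (Büchi/Engler type) in which the benzyl group is lost from the oxocarbenium intermediate, giving the allyl ester of the target F3. Pd(PPh3)4 and morpholine release 17.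

**Step 6 (iodine(III) ring contraction).** Simple methanol addition across the alkene or oxidation of the electron-rich arene could compete with the aryl shift. The fallback sets out from 6 and comes back at 8. Benzylic oxidation (CrO3, AcOH) gives 11,12-dimethoxyabieta-8,11,13-trien-7-one F4. Diazo transfer (2,4,6-triisopropylbenzenesulfonyl azide, KOH, 18-crown-6) gives 6-diazo-11,12-dimethoxyabieta-8,11,13-trien-7-one F5. Photochemical Wolff rearrangement in MeOH, followed by NaOMe equilibration, gives the ring-contracted methyl 11,12-dimethoxy-8(7→6)abeo-abieta-8,11,13-trien-7-oate F6. DIBAL-H at −78 °C gives 11,12-dimethoxy-8(7→6)abeo-abieta-8,11,13-trien-7-al F7, and HC(OMe)3/MeOH/PPTS converts it to 8.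

**Step 9 (global demethylation and oxidation).** BBr3 may attack the liberated aldehyde, or the triol may degrade at the doubly activated C6–H. The fallback sets out from 10 and comes back at 12. CAN in MeCN/H2O at 0 °C with acidic work-up oxidatively demethylates the 11,14-dimethoxy pair and unmasks the aldehyde, giving 12-O-methyltaiwaniaquinone A F8. LiOH in degassed THF/H2O, then acid, hydrolyses the vinylogous ester to 12.

Further compounds
F1 | step 13 | allyl (12E)-labda-8(17),12,14-trien-18-oate | C=C/C(C)=C/C[C@H]2C(=C)CC[C@@H]1[C@]2(C)CCC[C@@]1(C)C(=O)OCC=C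
F2 | step 13 | 12-O-benzyltaiwaniaquinone A | c1ccccc1COC1=C(C(C)C)C(=O)C2=C(C1=O)[C@@]1(C)CCCC(C)(C)[C@@H]1[C@H]2C=O
F3 | step 13 | allyl ester of target 17 | C=C1CC[C@@H]2[C@](C)(CCC[C@@]2(C)C(=O)OCC=C)[C@H]1C/C=C(\C)[C@@H]1C[C@@]23C(=O)[C@]1(C(C)C)C(=O)C(O)=C2[C@@]1(C)CCCC(C)(C)[C@@H]1[C@H]3C=O
F4 | step 6 | (5S,10S)-11,12-dimethoxyabieta-8,11,13-trien-7-one | COc1c(OC)c(C(C)C)cc2c1[C@@]1(C)CCCC(C)(C)[C@@H]1CC2=O
F5 | step 6 | (5S,10S)-6-diazo-11,12-dimethoxyabieta-8,11,13-trien-7-one | COc1c(OC)c(C(C)C)cc2c1[C@@]1(C)CCCC(C)(C)[C@@H]1C(=[N+]=[N-])C2=O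
F6 | step 6 | methyl (5S,6R,10S)-11,12-dimethoxy-8(7→6)abeo-abieta-8,11,13-trien-7-oate | COc1c(OC)c(C(C)C)cc2c1[C@@]1(C)CCCC(C)(C)[C@@H]1[C@H]2C(=O)OC
F7 | step 6 | (5S,6R,10S)-11,12-dimethoxy-8(7→6)abeo-abieta-8,11,13-trien-7-al | COc1c(OC)c(C(C)C)cc2c1[C@@]1(C)CCCC(C)(C)[C@@H]1[C@H]2C=O
F8 | step 9 | 12-O-methyltaiwaniaquinone A | COC1=C(C(C)C)C(=O)C2=C(C1=O)[C@@]1(C)CCCC(C)(C)[C@@H]1[C@H]2C=O
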